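The runs were generated by integration for substances that don't exist; noise was put on by code.

At the late end of the two earlier runs, at 50.0 h, the left-handed substrate stood at 20% in the south-east run and 20% in the north run, although the north run held 2.31 times the racemization catalyst. The right-handed substrate, which crossing would drain, stood higher in the north run, 44% against 40%. I saw no crossing above the scatter, so I pooled the runs; each summed pair of readings gives the fraction left of that enantiomer's own charge.

| flask | left-handed substrate | right-handed substrate | reagent | free catalyst | racemization catalyst | remark | time |
|---|---|---|---|---|---|---|---|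
| south-east | 0.020 M | 0.020 M | 0.050 M | 3.8 mM | 0.13 mM | run made earlier |  |
| north | 0.020 M | 0.020 M | 0.050 M | 3.8 mM | 0.30 mM | run made earlier |  |
| flask | 0.020 M | 0.020 M | 0.0500 M | 3.8 mM | 0.20 mM |  | 2.5 d |

| run | time / h | left-handed substrate / % | right-handed substrate / % | left-handed product / % |
|---|---|---|---|---|
| south-east | 10.0 | 37 | 50 | 10 |
| south-east | 20.0 | 34 | 45 | 19 |
| south-east | 30.0 | 27 | 46 | 22 |
| south-east | 40.0 | 22 | 42 | 30 |
| south-east | 50.0 | 20 | 40 | 31 |
| north | 10.0 | 39 | 48 | 12 |
| north | 20.0 | 32 | 47 | 19 |
| north | 30.0 | 29 | 46 | 24 |
| north | 40.0 | 24 | 46 | 27 |
| north | 50.0 | 20 | 44 | 32 |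

(readings scatter by 1.5 percentage points)

- free catalyst is single-handed; left-handed substrate and right-handed substrate are mirror images of each other, charged as a racemate, each of them at the stated concentration
- an excess is below zero if the other one leads

- part of the left-handed substrate and right-handed substrate charged together that has reacted at 2.5 d
- excess of left-handed product over right-handed product in the product at 2.5 d
- excess of right-handed substrate over left-handed substrate among what is left of the two at 2.5 d

The logarithmic loss rate of the left-handed substrate fell from 0.0274 h⁻¹ over the first readings to 0.0168 h⁻¹ as a mean over the last ones. But both mirror images meet the same reagent and free catalyst at each moment, so without crossing that slowing cancels in s = 5.26 (singly 4.11 and 7.17), the selectivity factor: the logarithm of the left-handed fraction remaining over that of the right-handed fraction remaining.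

Holding the mean rate to the asked time, I reckoned 33.8% of the left-handed charge remaining, and s then gave 81.4% of the right-handed. That meant c near 42.4%, eS near 41.3% and eP near 56.1%.

The forecast gave 43%, 65% and 40%, reasoning “so racemization looks weak”; its eP stood above mine.

The flask gave 42.1%, 63.2% and 44.6%.

    reagent + free catalyst + left-handed substrate → free catalyst + left-handed product (k = 2.80 M⁻² min⁻¹)
    reagent + free catalyst + right-handed substrate → free catalyst + right-handed product (k = 0.410 M⁻² min⁻¹)
    left-handed substrate + racemization catalyst ⇌ right-handed substrate + racemization catalyst, rate k3*[racemization catalyst]*[left-handed substrate] forward; the back reaction follows from the equilibrium constant (k = 0.560 M⁻¹ min⁻¹)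
    free catalyst ⇌ dormant form (K = 0.380, k = 6.10 × 10⁻⁴ min⁻¹)
    2 racemization catalyst ⇌ resting dimer, settled at all times (K = 8.50 × 10⁵ M⁻¹)

In this flask eP stood at 63.2% because the run ended at 2.5 d: the same flask carried on to 25.0 d gave 29.7%, with the left-handed substrate down to 0.834%. The crossing's relaxation half-life in this flask, 40.7 d, is long against the run. With 32% of the left-handed charge remaining, s gives 80.5% of the right-handed; the flask held 84%. In the neighbour with 0.20 M of reagent, 0.80% of the left-handed charge remaining gives 39.9% by s, and the computed value is 46%.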